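**Retrosynthetic overview**
1. The ester is made last by acylating the C6–OH of diol 17; C5–H and C6–OH come from the tertiary allylic alcohol 15 (C4–OH, C5=C6) by hydroxyl-directed epoxidation and radical epoxide opening.
2. Alcohol 15 comes from α,β-epoxy ketone 13 by Wharton transposition; 13 comes from bromo diketone 11 by an intramolecular Darzens annulation that forms the C4–C5 bond and the C4–O–C5 oxirane together.
3. The feature that allows this: in the cycloheptenone ring the ketone C6 acidifies its α-carbon C5, which also carries bromine, and the isopropyl ketone C4 hangs from the adjacent quaternary C1 through C2–C3, so aldol closure gives the cyclopentane and bromide displacement gives the oxirane.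
4. Ring order: the seven-membered ring first (ring-closing metathesis, C8=C9), then the five-membered ring and oxirane in the key step; 11 comes from aldehyde 3 by α-methoxy Wittig olefination and bromination.
5. The quaternary C1 is set first, by organocatalytic Michael addition of 2-methylpent-4-enal to isopropyl vinyl ketone.

Key step: step 7

Remark on numbering: daucane numbering is used in the text. C1 is the methyl-bearing ring-fusion carbon, C2 and C3 the cyclopentane CH2 groups, C4 the isopropyl carbinol carbon, C5 the ring-fusion CH, C6 the ester carbon, C7 a CH2, C8 the methyl-bearing alkene carbon, C9 the alkene CH, C10 a CH2; α is the face opposite the C1 methyl group.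
Assumption: in step 1 the catalyst antipode that delivers (S)-3 is used; the (1R,2R) label is the working choice and is exchanged for (1S,2S) if the sense of induction is the opposite.

Step 1
Reactants: 1 2-methylpent-4-enal (racemic); 2 4-methylpent-1-en-3-one
Product: 3 (2S)-2,6-dimethyl-5-oxo-2-(prop-2-en-1-yl)heptanal
Conditions: 1-[(1R,2R)-2-aminocyclohexyl]-3-[3,5-bis(trifluoromethyl)phenyl]thiourea (20 mol%), PhCO2H (20 mol%), toluene, rt
Reagents that add atoms: none
Why: Enamine-mediated asymmetric Michael addition of an α-branched aldehyde to a vinyl ketone; both enantiomers of 1 converge in the enamine, and the catalyst shields one enamine face while the thiourea binds the enone, so the quaternary C1 should form as S.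

Step 2
Reactants: 4 2-methylallylmagnesium chloride; 5 trimethyl orthoformate
Product: 6 4,4-dimethoxy-2-methylbut-1-ene
Conditions: THF then toluene, 80 °C; aq. NH4Cl
Reagents that add atoms: none
Why: Bodroux–Chichibabin substitution of one methoxy group of the orthoformate by the allylic Grignard reagent should give the acetal.

Step 3
Reactants: 6 4,4-dimethoxy-2-methylbut-1-ene
Product: 7 (1-methoxy-3-methylbut-3-en-1-yl)triphenylphosphonium tetrafluoroborate
Conditions: Ph3P·HBF4, MeCN, rt, methanol removed under reduced pressure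
Reagents that add atoms: triphenylphosphonium tetrafluoroborate, c1ccc([PH+](c2ccccc2)c2ccccc2)cc1.F[B-](F)(F)F
Why: Acid-mediated exchange of one acetal methoxy group for triphenylphosphine through the oxocarbenium ion, the known preparation of α-alkoxyalkyl phosphonium salts.

Step 4
Reactants: 3 (2S)-2,6-dimethyl-5-oxo-2-(prop-2-en-1-yl)heptanal; 7 (1-methoxy-3-methylbut-3-en-1-yl)triphenylphosphonium tetrafluoroborate
Product: 9 (6S)-8-methoxy-2,6,10-trimethyl-6-(prop-2-en-1-yl)undeca-7,10-dien-3-one (E/Z mixture), via phosphorus ylide 8 (not isolated)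
Conditions: KN(SiMe3)2, THF, −78 °C; then 3, −78 °C → rt
Reagents that add atoms: none
Why: Wittig olefination in which the aldehyde should react in preference to the hindered, enolizable isopropyl ketone; the enol ether geometry does not matter because it is erased in step 5.

Step 5
Reactants: 9 (6S)-8-methoxy-2,6,10-trimethyl-6-(prop-2-en-1-yl)undeca-7,10-dien-3-one
Product: 10 (6S)-7-bromo-2,6,10-trimethyl-6-(prop-2-en-1-yl)undec-10-ene-3,8-dione (both C7 epimers)
Conditions: N-bromosuccinimide, NaHCO3, THF/H2O, 0 °C
Reagents that add atoms: N-bromosuccinimide, O=C1CCC(=O)N1Br; water, O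
Why: Electrophilic bromination of the electron-rich enol ether at its β-carbon and hydrolysis of the oxocarbenium ion should place bromine only at C5 and the ketone only at C6, leaving the two unactivated alkenes untouched; both C5 epimers converge in step 7.

Step 6
Reactants: 10 (6S)-7-bromo-2,6,10-trimethyl-6-(prop-2-en-1-yl)undec-10-ene-3,8-dione
Product: 11 (6S)-7-bromo-3,6-dimethyl-6-(4-methyl-3-oxopentyl)cyclohept-3-en-1-one (both C7 epimers)
Conditions: second-generation Grubbs catalyst (5 mol%), 1,4-benzoquinone (10 mol%), CH2Cl2, 40 °C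
Reagents that add atoms: none
Why: Ring-closing metathesis of the allyl and 2-methylallyl groups should close the seven-membered ring with the trisubstituted C8=C9 alkene, helped by the quaternary C1; benzoquinone suppresses alkene migration.

Step 7
Reactants: 11 (6S)-7-bromo-3,6-dimethyl-6-(4-methyl-3-oxopentyl)cyclohept-3-en-1-one
Product: 13 (3R,3aR,8aS)-3,3a-epoxy-6,8a-dimethyl-3-(propan-2-yl)-1,2,3,3a,8,8a-hexahydroazulen-4(5H)-one, via potassium bromo-aldolate 12 (not isolated)
Conditions: KOtBu (2.5 equiv), t-BuOH/THF, 0 °C; then inverse quench into cold 10% aq. AcOH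
Reagents that add atoms: none
Why: Intramolecular Darzens condensation: under equilibrating tert-butoxide the bromo ketone is enolized at C5, the enolate adds to the isopropyl ketone C4 in a 5-(enolexo)-exo-trig aldol that forms the C4–C5 bond and closes the five-membered ring, and the alkoxide then displaces bromide from C5 in a 3-exo-tet closure to the oxirane. The closest known reaction type is the Darzens synthesis of α,β-epoxy ketones from α-halo ketones and ketone acceptors. The tether C2–C3 from C1 delivers C4 to the enolate face that carries C2, so in aldolate 12 bromine lies syn to the C1 methyl group, and only the potassium-chelated aldolate with the C4 oxygen anti to bromine can close; the aldol is reversible, so material should funnel through it. Inversion at C5 then puts the oxirane oxygen anti to the C1 methyl group, which fixes C4 as R and C5 as R relative to the S centre C1 and places the isopropyl group on the methyl face. The selectivity needed is enolization at C5 against C7: C7 enolization is reversible and unproductive whereas the C5 enolate is trapped irreversibly, and the neopentyl position of C5 disfavours Favorskii closure. With excess base the product rests as its extended enolate, and the inverse acidic quench protonates C7 kinetically so that the alkene stays at C8=C9.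

Step 8
Reactants: 13 (3R,3aR,8aS)-3,3a-epoxy-6,8a-dimethyl-3-(propan-2-yl)-1,2,3,3a,8,8a-hexahydroazulen-4(5H)-one
Product: 15 (3R,8aS)-6,8a-dimethyl-3-(propan-2-yl)-1,2,3,5,8,8a-hexahydroazulen-3-ol, via epoxy hydrazone 14 (not isolated)
Conditions: N2H4·H2O, AcOH (cat.), MeOH, 0 °C → rt
Reagents that add atoms: none
Why: Wharton transposition: the hydrazone opens the oxirane, and loss of dinitrogen leaves the C5=C6 alkene and the tertiary C4 alcohol, whose configuration is that of the oxirane C4–O bond.

Step 9
Reactants: 15 (3R,8aS)-6,8a-dimethyl-3-(propan-2-yl)-1,2,3,5,8,8a-hexahydroazulen-3-ol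
Product: 16 (3R,3aS,4R,8aS)-3a,4-epoxy-6,8a-dimethyl-3-(propan-2-yl)-1,2,3,3a,4,5,8,8a-octahydroazulen-3-ol
Conditions: VO(acac)2 (5 mol%), t-BuOOH, CH2Cl2, 0 °C → rt
Reagents that add atoms: tert-butyl hydroperoxide, CC(C)(C)OO
Why: Vanadium-catalysed hydroxyl-directed epoxidation should oxidize only the allylic C5=C6 alkene and deliver oxygen syn to the C4 hydroxyl (α face, also the face away from the methyl and isopropyl groups), which sets C6.

Step 10
Reactants: 16 (3R,3aS,4R,8aS)-3a,4-epoxy-6,8a-dimethyl-3-(propan-2-yl)-1,2,3,3a,4,5,8,8a-octahydroazulen-3-ol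
Product: 17 (3R,3aR,4R,8aS)-6,8a-dimethyl-3-(propan-2-yl)-1,2,3,3a,4,5,8,8a-octahydroazulene-3,4-diol
Conditions: Cp2TiCl2 (10 mol%), Mn dust, 2,4,6-collidine hydrochloride, 1,4-cyclohexadiene, THF, rt
Reagents that add atoms: none
Why: Titanocene-catalysed reductive epoxide opening (Cp2TiCl, trivalent titanium) should cleave the C5–O bond to the tertiary C5 radical while C6 keeps its oxygen and configuration; hydrogen-atom transfer from cyclohexadiene to the planar radical is expected on the α face, away from the cis-disposed C1 methyl and C4 isopropyl groups, which gives the trans ring fusion under kinetic control.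

Step 11
Reactants: 17 (3R,3aR,4R,8aS)-6,8a-dimethyl-3-(propan-2-yl)-1,2,3,3a,4,5,8,8a-octahydroazulene-3,4-diol; 18 3,4-dimethoxybenzoyl chloride
Product: 19 (3R,3aR,4R,8aS)-3-hydroxy-6,8a-dimethyl-3-(propan-2-yl)-1,2,3,3a,4,5,8,8a-octahydroazulen-4-yl 3,4-dimethoxybenzoate
Conditions: Et3N, DMAP (cat.), CH2Cl2, 0 °C → rt
Reagents that add atoms: none
Why: Nucleophilic-catalysed acylation should take place only at the secondary C6 hydroxyl, since the tertiary C4 hydroxyl is unreactive under these conditions.

**Compound list**
1 | 2-methylpent-4-enal (racemic) | O=CC(C)CC=C | starting material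
2 | 4-methylpent-1-en-3-one | C=CC(=O)C(C)C | starting material
3 | (2S)-2,6-dimethyl-5-oxo-2-(prop-2-en-1-yl)heptanal | O=C[C@](C)(CC=C)CCC(=O)C(C)C | intermediate
4 | 2-methylallylmagnesium chloride | C=C(C)C[Mg]Cl | starting material
5 | trimethyl orthoformate | COC(OC)OC | starting material
6 | 4,4-dimethoxy-2-methylbut-1-ene | C=C(C)CC(OC)OC | intermediate
7 | (1-methoxy-3-methylbut-3-en-1-yl)triphenylphosphonium tetrafluoroborate (racemic) | C=C(C)CC(OC)[P+](c1ccccc1)(c1ccccc1)c1ccccc1.F[B-](F)(F)F | intermediate
8 | (1-methoxy-3-methylbut-3-en-1-ylidene)triphenylphosphorane | C=C(C)CC(OC)=P(c1ccccc1)(c1ccccc1)c1ccccc1 | intermediate (not isolated)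
9 | (6S)-8-methoxy-2,6,10-trimethyl-6-(prop-2-en-1-yl)undeca-7,10-dien-3-one (E/Z mixture) | COC(CC(C)=C)=C[C@](C)(CC=C)CCC(=O)C(C)C | intermediate
10 | (6S)-7-bromo-2,6,10-trimethyl-6-(prop-2-en-1-yl)undec-10-ene-3,8-dione (C7 epimers) | CC(C)C(=O)CC[C@@](C)(CC=C)C(Br)C(=O)CC(C)=C | intermediate
11 | (6S)-7-bromo-3,6-dimethyl-6-(4-methyl-3-oxopentyl)cyclohept-3-en-1-one (C7 epimers) | CC(C)C(=O)CC[C@@]1(C)CC=C(C)CC(=O)C1Br | intermediate
12 | potassium alkoxide of the cis-fused bromo aldol (C4 oxygen α, C5 bromine β) | CC(C)[C@]1([O-])CC[C@@]2(C)CC=C(C)CC(=O)[C@@]12Br.[K+] | intermediate (not isolated)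
13 | (3R,3aR,8aS)-3,3a-epoxy-6,8a-dimethyl-3-(propan-2-yl)-1,2,3,3a,8,8a-hexahydroazulen-4(5H)-one | CC(C)[C@]12CC[C@@]3(C)CC=C(C)CC(=O)[C@@]31O2 | intermediate
14 | C6 hydrazone of 13 | CC(C)[C@]12CC[C@@]3(C)CC=C(C)CC(=NN)[C@@]31O2 | intermediate (not isolated)
15 | (3R,8aS)-6,8a-dimethyl-3-(propan-2-yl)-1,2,3,5,8,8a-hexahydroazulen-3-ol | CC(C)[C@]1(O)CC[C@@]2(C)CC=C(C)CC=C12 | intermediate
16 | (3R,3aS,4R,8aS)-3a,4-epoxy-6,8a-dimethyl-3-(propan-2-yl)-1,2,3,3a,4,5,8,8a-octahydroazulen-3-ol | CC(C)[C@]1(O)CC[C@@]2(C)CC=C(C)C[C@H]3O[C@@]123 | intermediate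
17 | (3R,3aR,4R,8aS)-6,8a-dimethyl-3-(propan-2-yl)-1,2,3,3a,4,5,8,8a-octahydroazulene-3,4-diol | O[C@@H]1CC(C)=CC[C@]2(C)CC[C@@](O)(C(C)C)[C@@H]12 | intermediate
18 | 3,4-dimethoxybenzoyl chloride | COc1ccc(C(Cl)=O)cc1OC | starting material
19 | (3R,3aR,4R,8aS)-3-hydroxy-6,8a-dimethyl-3-(propan-2-yl)-1,2,3,3a,4,5,8,8a-octahydroazulen-4-yl 3,4-dimethoxybenzoate | COc1ccc(C(=O)O[C@@H]2CC(C)=CC[C@]3(C)CC[C@@](O)(C(C)C)[C@@H]23)cc1OC | target

**Step count:** 11 steps in total; longest linear sequence 10 steps (2, 3, 4, 5, 6, 7, 8, 9, 10, 11).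

**Steps most likely to fail**

Step 7. The base may enolize 11 mainly toward C7, which is less hindered and allylic; this can lead to Favorskii-type ring contraction or to loss of the C8=C9 position on quench. The fallback removes the competing site before ring closure and restores the alkene afterwards. It sets out from 11: DBU in CH2Cl2 moves the alkene into conjugation to give (6R)-7-bromo-3,6-dimethyl-6-(4-methyl-3-oxopentyl)cyclohept-2-en-1-one F1, which has no α′ hydrogen other than the one at C5. LiN(SiMe3)2 in THF at −78 °C (kinetic α′-deprotonation of the enone) should then enolize only at C5 and give the conjugated epoxy enone (3R,3aR,8aR)-3,3a-epoxy-6,8a-dimethyl-3-(propan-2-yl)-1,2,3,3a,8,8a-hexahydroazulen-4(7H)-one F2. Treatment of F2 with KOtBu in t-BuOH and inverse quench into cold acetic acid (kinetic α-protonation of the extended enolate) should move the alkene back to C8=C9; the fallback comes back to the route at 13.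

Step 10. Hydrogen-atom transfer to the planar C5 radical may show poor facial selectivity and give the cis ring fusion, or the radical may be reduced further and eliminate. The fallback sets C5 by polar enolate protonation instead. It sets out from 13: SmI2 with MeOH in THF at −90 °C cleaves the C5–O bond next to the ketone, and the samarium enolate should be protonated at C5 from the face of the samarium-bound C4 oxygen to give the trans-fused β-hydroxy ketone (3R,3aS,8aS)-3-hydroxy-6,8a-dimethyl-3-(propan-2-yl)-1,2,3,3a,8,8a-hexahydroazulen-4(5H)-one F3. Reduction with Li in NH3/THF with t-BuOH at −78 °C should give the thermodynamically preferred equatorial C6 alcohol, anti to the axial C1 methyl group; the fallback comes back to the route at 17.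

Step 1. The enamine geometry (methyl against allyl) may be poorly controlled, so the quaternary centre may form with low enantioselectivity. The fallback uses a chiral auxiliary instead of a catalyst. It replaces 1 and 2 as the source of C1: it sets out from commercial (R)-valinol and 6-methyl-5-oxoheptanoic acid, which condense (toluene, reflux, water removal) to the bicyclic lactam (3R,8aR)-3,8a-di(propan-2-yl)hexahydro-5H-[1,3]oxazolo[3,2-a]pyridin-5-one F4. Deprotonation with LiN(iPr)2 and methylation with MeI gives the 6-methyl lactam F5; a second deprotonation and alkylation with allyl bromide, entering from the open face of the enolate, gives the quaternary lactam (3R,6S,8aR)-6-methyl-6-(prop-2-en-1-yl)-3,8a-di(propan-2-yl)hexahydro-5H-[1,3]oxazolo[3,2-a]pyridin-5-one F6 (the order of the two alkylations is exchanged if the other epimer forms). Reduction with NaAlH2(OCH2CH2OMe)2 and mild aqueous acidic hydrolysis releases the keto aldehyde; the fallback comes back to the route at 3.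

**Further compounds**
F1 | step 7 | (6R)-7-bromo-3,6-dimethyl-6-(4-methyl-3-oxopentyl)cyclohept-2-en-1-one | CC(C)C(=O)CC[C@@]1(C)CCC(C)=CC(=O)C1Br
F2 | step 7 | (3R,3aR,8aR)-3,3a-epoxy-6,8a-dimethyl-3-(propan-2-yl)-1,2,3,3a,8,8a-hexahydroazulen-4(7H)-one | CC(C)[C@]12CC[C@@]3(C)CCC(C)=CC(=O)[C@@]31O2
F3 | step 10 | (3R,3aS,8aS)-3-hydroxy-6,8a-dimethyl-3-(propan-2-yl)-1,2,3,3a,8,8a-hexahydroazulen-4(5H)-one | O=C1CC(C)=CC[C@]2(C)CC[C@@](O)(C(C)C)[C@@H]12
F4 | step 1 | (3R,8aR)-3,8a-di(propan-2-yl)hexahydro-5H-[1,3]oxazolo[3,2-a]pyridin-5-one | CC(C)[C@@H]1CO[C@@]2(C(C)C)CCCC(=O)N12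
F5 | step 1 | (3R,8aR)-6-methyl-3,8a-di(propan-2-yl)hexahydro-5H-[1,3]oxazolo[3,2-a]pyridin-5-one (C6 epimers) | CC(C)[C@@H]1CO[C@@]2(C(C)C)CCC(C)C(=O)N12
F6 | step 1 | (3R,6S,8aR)-6-methyl-6-(prop-2-en-1-yl)-3,8a-di(propan-2-yl)hexahydro-5H-[1,3]oxazolo[3,2-a]pyridin-5-one | CC(C)[C@@H]1CO[C@@]2(C(C)C)CC[C@@](C)(CC=C)C(=O)N12
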